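**Strategy.** Ring numbering: C1(=O), C2(OH), C3(alkyl), C4(=O), C5(OMe), C6(Me). Each quinone is disconnected across both ring C=C bonds, C5=C6 and C2=C3, into a C3–C4–C5 unit (one CH2–CO–CH2OMe end of an acyclic diketone) and a C6–C1–C2 unit (methyl but-2-ynoate). The route exploits the 1,3-related oxygens on C2 and C4 flanking C3 (a latent resorcinol) and the twofold symmetry about the tetradecane linker. One double Michael–Claisen [3+3] benzannulation of 1,20-dimethoxyicosane-2,19-dione should forge both rings as 2-alkyl-4-methoxy-5-methylresorcinols. Their only free position (C1) is then oxidized to the quinone carbonyl.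

Key step: step 2

Remark: the target has no stereocentre and is achiral, so no stereocontrol is needed and the given SMILES is taken as the complete structure.

**Step 1**
Reactants: 1 1,16-dibromohexadecane; 2 N,2-dimethoxy-N-methylacetamide (2.4 equiv)
Product: 4 1,20-dimethoxyicosane-2,19-dione, via hexadecane-1,16-diylbis(magnesium bromide) 3 (not isolated)
Conditions: Mg (2.5 equiv), cat. I2, THF, reflux; then 2 (2.4 equiv), THF, 0 °C → rt; 1 M HCl
Reagents that add atoms: magnesium (2.5 equiv), [Mg] (retained only in intermediate 3)
Why: Twofold Weinreb ketone synthesis: each of the two C–MgBr termini of 3 should add once to one molecule of the N-methoxy-N-methylamide, because the magnesium-chelated tetrahedral adduct does not collapse before the acidic quench, so two molecules of 2 are consumed per chain and the bis(methoxymethyl ketone) should form without over-addition.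

**Step 2**
Reactants: 4 1,20-dimethoxyicosane-2,19-dione; 5 methyl but-2-ynoate (2.3 equiv)
Product: 8 2,2'-(tetradecane-1,14-diyl)bis(4-methoxy-5-methylbenzene-1,3-diol), via bis-enoate Michael adduct 6 (not isolated), via bis-cyclohexenedione tautomer 7 (not isolated)
Conditions: t-BuOK (6 equiv), THF, 0 °C → rt; then MeOH, reflux, argon; 1 M HCl
Reagents that add atoms: none
Why: Proposed new method: a tandem Michael addition–Claisen (Dieckmann) [3+3] benzannulation is run at both chain ends, in which under equilibrating alkoxide each ketone should enolize mainly at the methoxy-bearing C5, this enolate adds to the methyl-bearing β-carbon C6 of the ynoate to give 6 (C5–C6 bond), and after proton transfer the C3 enolate attacks the ester carbon C2 with loss of methoxide (C3–C2 bond) to give 7, which tautomerizes to the resorcinol. The closest known reaction types are the consecutive Michael–Claisen synthesis of cyclohexane-1,3-diones from simple ketones and acrylates and the Michael–Dieckmann synthesis of resorcinols from acetonedicarboxylate enolates and alkynyl carbonyl compounds, whereas the direct union of an unactivated α-alkoxy ketone with an ynoate to a resorcinol is the untested part. Each ring closes in a 6-(enolendo)-exo-trig mode, which is allowed. No stereocentre is created, since the C5 centre and the alkene geometry of 6 are lost on aromatization. The step needs regioselection between C5 and C3 in the Michael event, which the higher acidity of the CH2OMe protons (inductive effect of the methoxy group) should secure, and C- over O-acylation with the right enoate geometry, which should follow because the E/Z isomers of 6 and any α-pyranone equilibrate through the dienolate and through ring opening by methoxide while formation of the aromatic resorcinolate is irreversible. The two ends, sixteen methylenes apart, should react independently.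

**Step 3**
Reactants: 8 2,2'-(tetradecane-1,14-diyl)bis(4-methoxy-5-methylbenzene-1,3-diol)
Product: 9 3,3'-(tetradecane-1,14-diyl)bis(2-hydroxy-5-methoxy-6-methylcyclohexa-2,5-diene-1,4-dione), the target
Conditions: Fremy's salt (5 equiv), aq. KH2PO4 buffer, acetone–H2O, 0 °C → rt
Reagents that add atoms: potassium nitrosodisulfonate (Fremy's salt), [O]N(S(=O)(=O)[O-])S(=O)(=O)[O-].[K+].[K+]
Why: Teuber oxidation: the aryloxyl radical of each resorcinol should be trapped by a second nitrosodisulfonate radical at C1, the only unsubstituted ring carbon (para to the C4 hydroxyl), and loss of imidodisulfonate gives the 1,4-quinone with the C2 hydroxyl retained as the vinylogous acid, as known for resorcinols that give 2-hydroxy-1,4-benzoquinones.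

**Compound list**
1 | 1,16-dibromohexadecane | BrCCCCCCCCCCCCCCCCBr | starting material
2 | N,2-dimethoxy-N-methylacetamide | COCC(=O)N(C)OC | starting material
3 | hexadecane-1,16-diylbis(magnesium bromide) | Br[Mg]CCCCCCCCCCCCCCCC[Mg]Br | intermediate (not isolated)
4 | 1,20-dimethoxyicosane-2,19-dione | COCC(=O)CCCCCCCCCCCCCCCCC(=O)COC | intermediate
5 | methyl but-2-ynoate | CC#CC(=O)OC | starting material
6 | dimethyl 4,23-dimethoxy-3,24-dimethyl-5,22-dioxohexacosa-2,24-dienedioate (alkene geometry and the two transient CH(OMe) centres undefined) | COC(=O)C=C(C)C(OC)C(=O)CCCCCCCCCCCCCCCCC(=O)C(OC)C(C)=CC(=O)OC | intermediate (not isolated)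
7 | 2,2'-(tetradecane-1,14-diyl)bis(4-methoxy-5-methylcyclohex-4-ene-1,3-dione), keto tautomer of 8, present as its enolate | COC1=C(C)CC(=O)C(CCCCCCCCCCCCCCC2C(=O)CC(C)=C(OC)C2=O)C1=O | intermediate (not isolated)
8 | 2,2'-(tetradecane-1,14-diyl)bis(4-methoxy-5-methylbenzene-1,3-diol) | Cc1cc(O)c(CCCCCCCCCCCCCCc2c(O)cc(C)c(OC)c2O)c(O)c1OC | intermediate
9 | 3,3'-(tetradecane-1,14-diyl)bis(2-hydroxy-5-methoxy-6-methylcyclohexa-2,5-diene-1,4-dione) | COC1=C(C)C(=O)C(O)=C(CCCCCCCCCCCCCCC2=C(O)C(=O)C(C)=C(OC)C2=O)C1=O | target

Total step count: 3
Longest linear sequence: 3 steps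

**Steps most likely to fail**

Step 2 (key step, proposed new method). The conjugate addition may run through the alkyl-side (C3) enolate as well as the methoxy-side (C5) enolate, which would transpose the alkyl and methyl groups relative to the methoxy group. The cascade may also stop after O-acylation at the α-pyranone. The fallback sets out from 4 and comes back at 8, and makes the two C–C bonds in separate, known Lewis-acid and base steps through an isolable enol derivative whose regiochemistry can be assigned. Diketone 4 is silylated under equilibrating soft-enolization conditions (TMSCl, NaI, Et3N, MeCN) to (1Z,19Z)-1,20-dimethoxy-2,19-bis(trimethylsilyloxy)icosa-1,19-diene F1, which is freed from any regioisomer. Methyl 3,3-dimethoxybutanoate F2 (from methyl acetoacetate, HC(OMe)3, cat. TsOH, MeOH) is then added in a TMSOTf-catalysed Mukaiyama aldol-type reaction of the ketal (CH2Cl2, −78 °C). This should give dimethyl 3,4,23,24-tetramethoxy-3,24-dimethyl-5,22-dioxohexacosanedioate F3 with the C5–C6 bonds in place. NaOMe in MeOH at reflux then eliminates methanol and effects Dieckmann closure and aromatization to 8.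

Step 3. Oxidation may also occur at the position para to the C2 hydroxyl with loss of the methoxy group, and the electron-rich rings may undergo radical coupling or over-oxidation. Oxidation of both rings may also be incomplete because of poor solubility. The fallback sets out from 8 and comes back at 9, and introduces the C1 oxygen by C–C bond formation and rearrangement instead of radical oxidation. Vilsmeier–Haack formylation (POCl3, DMF; aq. NaOAc) at the only free ring position should give 3,3'-(tetradecane-1,14-diyl)bis(2,4-dihydroxy-5-methoxy-6-methylbenzaldehyde) F4. Dakin oxidation (H2O2, NaOH, THF–H2O, argon; then acid) should give 3,3'-(tetradecane-1,14-diyl)bis(5-methoxy-6-methylbenzene-1,2,4-triol) F5. This triol is oxidized by air (or FeCl3) to 9.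

Step 1. Formation of the twofold Grignard reagent may be incomplete and accompanied by Wurtz-type chain coupling, and the Grignard reagent may deprotonate the α-methoxy C–H of the amide in place of adding to it. The fallback sets out from 2 and comes back at 4, and uses an sp-carbon nucleophile followed by reduction. Hexadeca-1,15-diyne F6 (from 1,12-dibromododecane and lithium acetylide–ethylenediamine, DMSO) is deprotonated twice (n-BuLi, THF, −78 °C) and added to two equivalents of 2. This should give 1,20-dimethoxyicosa-3,17-diyne-2,19-dione F7, and hydrogenation (H2, Pd/C, EtOAc) returns to 4.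

**Further compounds**
F1 | step 2 | (1Z,19Z)-1,20-dimethoxy-2,19-bis(trimethylsilyloxy)icosa-1,19-diene | CO/C=C(\O[Si](C)(C)C)CCCCCCCCCCCCCCCC/C(O[Si](C)(C)C)=C/OC
F2 | step 2 | methyl 3,3-dimethoxybutanoate | COC(=O)CC(C)(OC)OC
F3 | step 2 | dimethyl 3,4,23,24-tetramethoxy-3,24-dimethyl-5,22-dioxohexacosanedioate (diastereomer mixture) | COC(=O)CC(C)(OC)C(OC)C(=O)CCCCCCCCCCCCCCCCC(=O)C(OC)C(C)(OC)CC(=O)OC
F4 | step 3 | 3,3'-(tetradecane-1,14-diyl)bis(2,4-dihydroxy-5-methoxy-6-methylbenzaldehyde) | O=Cc1c(C)c(OC)c(O)c(CCCCCCCCCCCCCCc2c(O)c(C=O)c(C)c(OC)c2O)c1O
F5 | step 3 | 3,3'-(tetradecane-1,14-diyl)bis(5-methoxy-6-methylbenzene-1,2,4-triol) | Oc1c(C)c(OC)c(O)c(CCCCCCCCCCCCCCc2c(O)c(O)c(C)c(OC)c2O)c1O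
F6 | step 1 | hexadeca-1,15-diyne | C#CCCCCCCCCCCCCCC#C
F7 | step 1 | 1,20-dimethoxyicosa-3,17-diyne-2,19-dione | COCC(=O)C#CCCCCCCCCCCCCCC#CC(=O)COC
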